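**Retrosynthetic overview**

1. Feature: in the 14-membered lactone (ring atoms C1, the lactone carbonyl, to C13, the ethyl carbinol, plus the ring oxygen between C13 and C1) the diene C10(=CH2)–C11H=C12(CH3) holds the C10–C11 single bond between two sp2 carbons. An intramolecular Stille coupling of a C10 alkenyl bromide with a C11 (Z)-alkenylstannane makes this bond and closes the only ring.
2. Seco β-keto ester ⇒ C1–O13 ester bond (Yamaguchi) and oxidation at C3; C2–C3 ⇒ Evans syn-aldol on the C3 aldehyde (sets C2).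
3. C6 methyl enol ether ⇒ C6≡C7 alkyne by tethered syn-hydrosilylation, iododesilylation and copper-catalysed methoxylation; C5–C6 ⇒ alkynyl opening of a Sharpless epoxide (sets C4).
4. C8 and the C10 bromide ⇒ Evans alkylation with 2,3-dibromopropene; the C11–C13 stannyl alcohol ⇒ anti-carbomagnesiation/iodination of pent-1-yn-3-ol, oxidation, CBS reduction (sets C13), stannylation.
5. After ring closure, buffered HF·pyridine frees the C4 hydroxyl and the hydroxymethyl group.

Key step: step 23

Remark: C2 lies between the lactone and ketone carbonyl groups and can epimerise through the enol; it is set by auxiliary control in step 15 and every later step is run without base, on the assumption that the 2R configuration of the isolated compound then persists.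

**Route**

Step 1
Reactants: 1 (R)-4-benzyl-3-propionyloxazolidin-2-one; 2 2,3-dibromopropene
Product: 4 (R)-4-benzyl-3-[(S)-4-bromo-2-methylpent-4-enoyl]oxazolidin-2-one, via sodium (Z)-enolate 3 (not isolated)
Conditions: NaN(SiMe3)2, THF, −78 °C; then 2, −78 → −40 °C
Reagents that add atoms: none
Why: Evans asymmetric alkylation: the chelated sodium (Z)-enolate reacts at the allylic C–Br bond of 2 (SN2) on the face away from the benzyl group and so sets C8 (S), while the alkenyl bromide that later becomes C10–Br is inert.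

Step 2
Reactants: 4 (R)-4-benzyl-3-[(S)-4-bromo-2-methylpent-4-enoyl]oxazolidin-2-one
Product: 5 (S)-4-bromo-2-methylpent-4-en-1-ol
Conditions: LiBH4, MeOH (1 equiv), Et2O, 0 °C
Reagents that add atoms: none
Why: Reductive removal of the auxiliary: LiBH4 reduces the activated imide carbonyl to the primary alcohol without touching the alkenyl bromide or the C8 centre.

Step 3
Reactants: 5 (S)-4-bromo-2-methylpent-4-en-1-ol
Product: 6 (S)-4-bromo-2-methylpent-4-enal
Conditions: Dess–Martin periodinane, pyridine, CH2Cl2, 0 °C → rt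
Reagents that add atoms: none
Why: Dess–Martin oxidation under pyridine buffering should give the α-branched aldehyde without epimerisation at C8, and the volatile product is used directly in solution.

Step 4
Reactants: 6 (S)-4-bromo-2-methylpent-4-enal
Product: 7 (S)-2-bromo-4-methylhex-1-en-5-yne
Conditions: dimethyl (1-diazo-2-oxopropyl)phosphonate, K2CO3, MeOH, 0 °C → rt
Reagents that add atoms: dimethyl (1-diazo-2-oxopropyl)phosphonate COP(=O)(OC)C(=[N+]=[N-])C(C)=O
Why: Ohira–Bestmann (Seyferth–Gilbert) homologation: the diazophosphonate anion made in situ adds to the aldehyde and the alkylidene carbene rearranges to the terminal alkyne, so that the former aldehyde carbon becomes C7 and the new carbon C6, under carbonate conditions mild enough to keep C8.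

Step 5
Reactants: 8 2-methylenepropane-1,3-diol
Product: 10 2-[(tert-butyldimethylsilyloxy)methyl]prop-2-en-1-ol, via monosodium alkoxide 9 (not isolated)
Conditions: NaH (1 equiv), THF, 0 °C → rt; then t-BuMe2SiCl (1 equiv)
Reagents that add atoms: tert-butyldimethylsilyl chloride CC(C)(C)[Si](C)(C)Cl
Why: Monosilylation through the sparingly soluble monosodium alkoxide (O-silylation of an alkoxide) differentiates the two hydroxyls of the symmetric diol.

Step 6
Reactants: 10 2-[(tert-butyldimethylsilyloxy)methyl]prop-2-en-1-ol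
Product: 11 (R)-{2-[(tert-butyldimethylsilyloxy)methyl]oxiran-2-yl}methanol
Conditions: Ti(OiPr)4 (cat.), D-(−)-diisopropyl tartrate, t-BuOOH, 4 Å molecular sieves, CH2Cl2, −20 °C
Reagents that add atoms: tert-butyl hydroperoxide CC(C)(C)OO
Why: Sharpless asymmetric epoxidation: with the D-(−)-tartrate ligand the titanium-bound peroxide is delivered to one face of the 2-substituted allylic alcohol, which sets the quaternary carbon C4 by reagent control; the free hydroxymethyl arm is the future C3 and the silylated arm the future hydroxymethyl group.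

Step 7
Reactants: 11 (R)-{2-[(tert-butyldimethylsilyloxy)methyl]oxiran-2-yl}methanol
Product: 12 (S)-2-[(tert-butyldimethylsilyloxy)methyl]-2-[(triethylsilyloxy)methyl]oxirane
Conditions: Et3SiCl, imidazole, CH2Cl2, 0 °C
Reagents that add atoms: chlorotriethylsilane CC[Si](Cl)(CC)CC
Why: O-Silylation of the primary alcohol as its triethylsilyl ether, chosen because this ether is stable to base yet can later be cleaved in the presence of the TBS and tertiary triethylsilyl ethers.

Step 8
Reactants: 7 (S)-2-bromo-4-methylhex-1-en-5-yne; 12 (S)-2-[(tert-butyldimethylsilyloxy)methyl]-2-[(triethylsilyloxy)methyl]oxirane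
Product: 14 (2S,6S)-8-bromo-2-[(tert-butyldimethylsilyloxy)methyl]-6-methyl-1-(triethylsilyloxy)non-8-en-4-yn-2-ol (C3–C10 fragment; tertiary alcohol at C4), via lithium acetylide 13 (not isolated)
Conditions: n-BuLi (1.0 equiv), THF, −78 °C; then BF3·OEt2, 12, −78 °C
Reagents that add atoms: none
Why: BF3-promoted alkynyl opening of an epoxide (Yamaguchi alkynylation): the lithium acetylide attacks the unsubstituted CH2 terminus in an SN2 fashion, forming C5–C6 and leaving C4 untouched, and deprotonation of the alkyne by n-BuLi at −78 °C is much faster than bromine–lithium exchange at the alkenyl bromide.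

Step 9
Reactants: 14 (2S,6S)-8-bromo-2-[(tert-butyldimethylsilyloxy)methyl]-6-methyl-1-(triethylsilyloxy)non-8-en-4-yn-2-ol
Product: 16 (3E,5S)-3-[(2S)-4-bromo-2-methylpent-4-en-1-ylidene]-5-[(tert-butyldimethylsilyloxy)methyl]-2,2-dimethyl-5-[(triethylsilyloxy)methyl]-1,2-oxasilolane, via dimethylsilyl ether 15 (not isolated)
Conditions: Me2SiHCl, Et3N, DMAP (cat.), CH2Cl2, 0 °C → rt; filtration, evaporation; then Pt2[(CH2=CHSiMe2)2O]3 (1 mol %), THF, rt
Reagents that add atoms: chlorodimethylsilane C[SiH](C)Cl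
Why: Tethered hydrosilylation: O-silylation of the tertiary alcohol followed by platinum-catalysed intramolecular syn addition of Si–H in the 5-exo-dig mode puts silicon on C6 and hydrogen on C7, which fixes both the position of the future oxygen and the cis relation of C5 and C8.

Step 10
Reactants: 16 (3E,5S)-3-[(2S)-4-bromo-2-methylpent-4-en-1-ylidene]-5-[(tert-butyldimethylsilyloxy)methyl]-2,2-dimethyl-5-[(triethylsilyloxy)methyl]-1,2-oxasilolane
Product: 17 (2S,4E,6S)-8-bromo-2-[(tert-butyldimethylsilyloxy)methyl]-4-iodo-6-methyl-1-(triethylsilyloxy)nona-4,8-dien-2-ol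
Conditions: N-iodosuccinimide, (CF3)2CHOH, 0 °C; aq. NaHCO3/Na2S2O3 work-up
Reagents that add atoms: N-iodosuccinimide O=C1CCC(=O)N1I
Why: Iododesilylation of an alkenylsilane: ipso attack of iodonium at C6 through a β-silyl-stabilised cation replaces silicon by iodine with retention of the alkene geometry in the ionising solvent, and the residual Si–O bond is hydrolysed in the work-up.

Step 11
Reactants: 17 (2S,4E,6S)-8-bromo-2-[(tert-butyldimethylsilyloxy)methyl]-4-iodo-6-methyl-1-(triethylsilyloxy)nona-4,8-dien-2-ol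
Product: 18 (2S,4E,6S)-8-bromo-2-[(tert-butyldimethylsilyloxy)methyl]-4-iodo-6-methyl-1,2-bis(triethylsilyloxy)nona-4,8-diene
Conditions: Et3SiOTf, 2,6-lutidine, CH2Cl2, −78 → 0 °C
Reagents that add atoms: triethylsilyl trifluoromethanesulfonate CC[Si](CC)(CC)OS(=O)(=O)C(F)(F)F
Why: Silylation of the hindered tertiary alcohol with the silyl triflate (O-silylation), which also removes the free hydroxyl that would otherwise close an oxetane onto C6 under the copper conditions of the next step.

Step 12
Reactants: 18 (2S,4E,6S)-8-bromo-2-[(tert-butyldimethylsilyloxy)methyl]-4-iodo-6-methyl-1,2-bis(triethylsilyloxy)nona-4,8-diene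
Product: 19 (2S,4E,6S)-8-bromo-2-[(tert-butyldimethylsilyloxy)methyl]-4-methoxy-6-methyl-1,2-bis(triethylsilyloxy)nona-4,8-diene
Conditions: CuI (10 mol %), 3,4,7,8-tetramethyl-1,10-phenanthroline (20 mol %), Cs2CO3, MeOH (5 equiv), toluene, 80 °C
Reagents that add atoms: methanol CO
Why: Copper-catalysed Ullmann-type C–O coupling of an alkenyl iodide with an alcohol proceeds with retention and should give the methyl enol ether with C5 and C8 cis, the C–I bond reacting well below the temperature at which the C10–Br bond or the silyl ethers respond.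

Step 13
Reactants: 19 (2S,4E,6S)-8-bromo-2-[(tert-butyldimethylsilyloxy)methyl]-4-methoxy-6-methyl-1,2-bis(triethylsilyloxy)nona-4,8-diene
Product: 20 (2S,4E,6S)-8-bromo-2-[(tert-butyldimethylsilyloxy)methyl]-4-methoxy-6-methyl-2-(triethylsilyloxy)nona-4,8-dien-1-ol
Conditions: HF·pyridine, pyridine, THF, 0 °C
Reagents that add atoms: none
Why: Selective fluoride-mediated desilylation: under pyridine-buffered HF·pyridine the unhindered primary triethylsilyl ether is cleaved before the primary TBS and the tertiary triethylsilyl ether, and the buffer keeps the enol ether from protonation.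

Step 14
Reactants: 20 (2S,4E,6S)-8-bromo-2-[(tert-butyldimethylsilyloxy)methyl]-4-methoxy-6-methyl-2-(triethylsilyloxy)nona-4,8-dien-1-ol
Product: 21 (2R,4E,6S)-8-bromo-2-[(tert-butyldimethylsilyloxy)methyl]-4-methoxy-6-methyl-2-(triethylsilyloxy)nona-4,8-dienal (C3 aldehyde)
Conditions: Dess–Martin periodinane, pyridine, CH2Cl2, 0 °C
Reagents that add atoms: none
Why: Dess–Martin oxidation with pyridine buffer gives the C3 aldehyde, which has no α-hydrogen (C4 is quaternary) and so cannot epimerise or enolise.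

Step 15
Reactants: 1 (R)-4-benzyl-3-propionyloxazolidin-2-one; 21 (2R,4E,6S)-8-bromo-2-[(tert-butyldimethylsilyloxy)methyl]-4-methoxy-6-methyl-2-(triethylsilyloxy)nona-4,8-dienal
Product: 23 (R)-4-benzyl-3-[(2R,3R,4R,6E,8S)-10-bromo-4-[(tert-butyldimethylsilyloxy)methyl]-3-hydroxy-6-methoxy-2,8-dimethyl-4-(triethylsilyloxy)undeca-6,10-dienoyl]oxazolidin-2-one, via dibutylboron (Z)-enolate 22 (not isolated)
Conditions: 1, Bu2BOTf, Et3N, CH2Cl2, −78 → 0 °C; then 21, −78 → 0 °C; pH 7 buffer/MeOH work-up
Reagents that add atoms: none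
Why: Evans syn-aldol reaction: the dibutylboron (Z)-enolate adds through a closed Zimmerman–Traxler transition state on the enolate face fixed by the (R)-benzyl auxiliary, which sets C2 (R) independently of the chiral aldehyde, the accompanying C3 carbinol (R, syn) being destined for oxidation.

Step 16
Reactants: 23 (R)-4-benzyl-3-[(2R,3R,4R,6E,8S)-10-bromo-4-[(tert-butyldimethylsilyloxy)methyl]-3-hydroxy-6-methoxy-2,8-dimethyl-4-(triethylsilyloxy)undeca-6,10-dienoyl]oxazolidin-2-one
Product: 25 (2R,3R,4R,6E,8S)-10-bromo-4-[(tert-butyldimethylsilyloxy)methyl]-3-hydroxy-6-methoxy-2,8-dimethyl-4-(triethylsilyloxy)undeca-6,10-dienoic acid, via lithium percarboxylate 24 (not isolated)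
Conditions: LiOH, H2O2, THF/H2O, 0 °C; then aq. Na2SO3, 0 °C; pH 7 phosphate work-up
Reagents that add atoms: hydrogen peroxide (as lithium hydroperoxide) OO
Why: Hydroperoxide cleavage of the N-acyl oxazolidinone at the exocyclic carbonyl releases the acid and the auxiliary without retro-aldol, and reduction of the peracid with sulfite before neutralisation and a pH 7 work-up (acid kept as its triethylammonium salt) protect the enol ether.

Step 17
Reactants: 26 pent-1-yn-3-ol (racemic)
Product: 28 (Z)-1-iodo-2-methylpent-1-en-3-ol (racemic), via oxamagnesacycle 27 (not isolated)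
Conditions: MeMgBr (3 equiv), CuI (10 mol %), THF, −20 °C → rt; then I2, −78 → 0 °C
Reagents that add atoms: methylmagnesium bromide C[Mg]Br; iodine II
Why: Copper-catalysed anti-carbomagnesiation of a propargylic alkoxide: methyl adds to C12 and magnesium to C11 on the side of the alkoxide in a five-membered chelate, and iodinolysis with retention gives the (Z)-iodoalkene with iodine cis to the carbinol carbon.

Step 18
Reactants: 28 (Z)-1-iodo-2-methylpent-1-en-3-ol (racemic)
Product: 29 (Z)-1-iodo-2-methylpent-1-en-3-one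
Conditions: Dess–Martin periodinane, pyridine, CH2Cl2, 0 °C, exclusion of light
Reagents that add atoms: none
Why: Dess–Martin oxidation of the racemic allylic alcohol gives the enone, which erases the C13 centre so that it can be set anew by asymmetric reduction.

Step 19
Reactants: 29 (Z)-1-iodo-2-methylpent-1-en-3-one
Product: 30 (S,Z)-1-iodo-2-methylpent-1-en-3-ol
Conditions: (R)-2-methyl-CBS-oxazaborolidine [(R)-5,5-diphenyl-2-methyl-3,4-propano-1,3,2-oxazaborolidine] (20 mol %), BH3·SMe2, THF, −30 °C; MeOH quench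
Reagents that add atoms: none
Why: Corey–Bakshi–Shibata reduction: the ketone binds the (R)-oxazaborolidine with the α-branched alkenyl group as the large substituent and ethyl as the small one, and intramolecular hydride delivery sets C13 (S).

Step 20
Reactants: 30 (S,Z)-1-iodo-2-methylpent-1-en-3-ol
Product: 31 (S,Z)-2-methyl-1-(trimethylstannyl)pent-1-en-3-ol
Conditions: Me3SnSnMe3, Pd(PPh3)4 (5 mol %), iPr2NEt, THF, 60 °C
Reagents that add atoms: hexamethylditin C[Sn](C)(C)[Sn](C)(C)C
Why: Palladium-catalysed stannylation of an alkenyl iodide with hexamethylditin (oxidative addition, Sn–Sn transmetalation, reductive elimination) replaces iodine by trimethylstannyl with retention of the Z geometry and tolerates the free hydroxyl.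

Step 21
Reactants: 25 (2R,3R,4R,6E,8S)-10-bromo-4-[(tert-butyldimethylsilyloxy)methyl]-3-hydroxy-6-methoxy-2,8-dimethyl-4-(triethylsilyloxy)undeca-6,10-dienoic acid; 31 (S,Z)-2-methyl-1-(trimethylstannyl)pent-1-en-3-ol
Product: 33 (S,Z)-2-methyl-1-(trimethylstannyl)pent-1-en-3-yl (2R,3R,4R,6E,8S)-10-bromo-4-[(tert-butyldimethylsilyloxy)methyl]-3-hydroxy-6-methoxy-2,8-dimethyl-4-(triethylsilyloxy)undeca-6,10-dienoate, via mixed anhydride 32 (not isolated)
Conditions: 2,4,6-trichlorobenzoyl chloride, Et3N, THF, rt; then 31, DMAP, toluene, rt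
Reagents that add atoms: none
Why: Yamaguchi esterification: the mixed anhydride transfers the acyl group via the DMAP acylpyridinium to the allylic hydroxyl of 31, the C3 hydroxyl of the acid being a secondary alcohol flanked by the fully substituted C4 and too hindered to compete.

Step 22
Reactants: 33 (S,Z)-2-methyl-1-(trimethylstannyl)pent-1-en-3-yl (2R,3R,4R,6E,8S)-10-bromo-4-[(tert-butyldimethylsilyloxy)methyl]-3-hydroxy-6-methoxy-2,8-dimethyl-4-(triethylsilyloxy)undeca-6,10-dienoate
Product: 34 (S,Z)-2-methyl-1-(trimethylstannyl)pent-1-en-3-yl (2R,4R,6E,8S)-10-bromo-4-[(tert-butyldimethylsilyloxy)methyl]-6-methoxy-2,8-dimethyl-3-oxo-4-(triethylsilyloxy)undeca-6,10-dienoate (seco β-keto ester)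
Conditions: Dess–Martin periodinane, pyridine, CH2Cl2, 0 °C → rt
Reagents that add atoms: none
Why: Dess–Martin oxidation of the C3 carbinol to the ketone under base-free, pyridine-buffered conditions gives the β-keto ester while C2, now flanked by two carbonyl groups, keeps its configuration.

Step 23
Reactants: 34 (S,Z)-2-methyl-1-(trimethylstannyl)pent-1-en-3-yl (2R,4R,6E,8S)-10-bromo-4-[(tert-butyldimethylsilyloxy)methyl]-6-methoxy-2,8-dimethyl-3-oxo-4-(triethylsilyloxy)undeca-6,10-dienoate
Product: 35 (3R,5R,7E,9S,12Z,14S)-5-[(tert-butyldimethylsilyloxy)methyl]-14-ethyl-7-methoxy-3,9,13-trimethyl-11-methylidene-5-(triethylsilyloxy)-1-oxacyclotetradeca-7,12-diene-2,4-dione (bis-silyl ether of the target)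
Conditions: Pd2(dba)3 (10 mol %), AsPh3 (40 mol %), CuI (20 mol %), DMF, 1 mM, slow addition of 34, 25 → 45 °C
Reagents that add atoms: none
Why: Oxidative addition of the C10–Br bond of the 2-bromoalkene to zerovalent palladium, transfer of the C11 alkenyl group from tin (helped by CuI through a transient alkenylcopper species) and reductive elimination form the C10–C11 bond with retention at both alkenes; this is a Stille cross-coupling run intramolecularly, the known way to close macrocyclic 1,3-dienes from alkenyl halide–alkenylstannane seco compounds. The 14-membered lactone closes by end-to-end union of the two alkenyl termini on a chain already bent by the Z C11=C12 alkene, the enol ether and the ester. No stereocentre is formed, and the C11=C12 and C6=C7 geometries are fixed beforehand and carried through. The selectivity needed is ring closure against oligomerisation, which high dilution and slow addition secure, and only one C–Br/C–Sn pair is present. The weakly bound AsPh3 ligand and the trimethylstannyl group speed transmetalation so that the coupling runs near room temperature without base, which leaves the β-keto ester (C2), both silyl ethers and the enol ether untouched.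

Step 24
Reactants: 35 (3R,5R,7E,9S,12Z,14S)-5-[(tert-butyldimethylsilyloxy)methyl]-14-ethyl-7-methoxy-3,9,13-trimethyl-11-methylidene-5-(triethylsilyloxy)-1-oxacyclotetradeca-7,12-diene-2,4-dione
Product: 36 (3R,5R,7E,9S,12Z,14S)-14-ethyl-5-hydroxy-5-(hydroxymethyl)-7-methoxy-3,9,13-trimethyl-11-methylidene-1-oxacyclotetradeca-7,12-diene-2,4-dione (target)
Conditions: HF·pyridine, pyridine, THF, 0 °C → rt
Reagents that add atoms: none
Why: Fluoride-mediated cleavage of both silyl ethers with pyridine-buffered HF·pyridine, conditions without aqueous acid or base, should leave the methyl enol ether, the diene and the epimerisable C2 centre as they are and give the target.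

**Compound list**

1 | (R)-4-benzyl-3-propionyloxazolidin-2-one | CCC(=O)N1[C@H](Cc2ccccc2)COC1=O | starting material
2 | 2,3-dibromopropene | BrCC(Br)=C | starting material
3 | sodium (Z)-enolate of 1 | [Na+].C/C=C(\[O-])N1[C@H](Cc2ccccc2)COC1=O | intermediate (not isolated)
4 | (R)-4-benzyl-3-[(S)-4-bromo-2-methylpent-4-enoyl]oxazolidin-2-one | C=C(Br)C[C@H](C)C(=O)N1[C@H](Cc2ccccc2)COC1=O | intermediate
5 | (S)-4-bromo-2-methylpent-4-en-1-ol | C=C(Br)C[C@H](C)CO | intermediate
6 | (S)-4-bromo-2-methylpent-4-enal | C=C(Br)C[C@H](C)C=O | intermediate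
7 | (S)-2-bromo-4-methylhex-1-en-5-yne | C=C(Br)C[C@H](C)C#C | intermediate
8 | 2-methylenepropane-1,3-diol | C=C(CO)CO | starting material
9 | monosodium alkoxide of 8 | [Na+].[O-]CC(=C)CO | intermediate (not isolated)
10 | 2-[(tert-butyldimethylsilyloxy)methyl]prop-2-en-1-ol | C=C(CO)CO[Si](C)(C)C(C)(C)C | intermediate
11 | (R)-{2-[(tert-butyldimethylsilyloxy)methyl]oxiran-2-yl}methanol | OC[C@]1(CO[Si](C)(C)C(C)(C)C)CO1 | intermediate
12 | (S)-2-[(tert-butyldimethylsilyloxy)methyl]-2-[(triethylsilyloxy)methyl]oxirane | CC[Si](CC)(CC)OC[C@]1(CO[Si](C)(C)C(C)(C)C)CO1 | intermediate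
13 | lithium acetylide of 7 | [Li+].[C-]#C[C@@H](C)CC(Br)=C | intermediate (not isolated)
14 | (2S,6S)-8-bromo-2-[(tert-butyldimethylsilyloxy)methyl]-6-methyl-1-(triethylsilyloxy)non-8-en-4-yn-2-ol | C=C(Br)C[C@H](C)C#CC[C@](O)(CO[Si](CC)(CC)CC)CO[Si](C)(C)C(C)(C)C | intermediate
15 | dimethylsilyl ether of 14 (O–SiHMe2 on the tertiary oxygen) | C=C(Br)C[C@H](C)C#CC[C@](O[SiH](C)C)(CO[Si](CC)(CC)CC)CO[Si](C)(C)C(C)(C)C | intermediate (not isolated)
16 | (3E,5S)-3-[(2S)-4-bromo-2-methylpent-4-en-1-ylidene]-5-[(tert-butyldimethylsilyloxy)methyl]-2,2-dimethyl-5-[(triethylsilyloxy)methyl]-1,2-oxasilolane | C=C(Br)C[C@H](C)/C=C1\C[C@](CO[Si](CC)(CC)CC)(CO[Si](C)(C)C(C)(C)C)O[Si]1(C)C | intermediate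
17 | (2S,4E,6S)-8-bromo-2-[(tert-butyldimethylsilyloxy)methyl]-4-iodo-6-methyl-1-(triethylsilyloxy)nona-4,8-dien-2-ol | C=C(Br)C[C@H](C)/C=C(I)\C[C@](O)(CO[Si](CC)(CC)CC)CO[Si](C)(C)C(C)(C)C | intermediate
18 | (2S,4E,6S)-8-bromo-2-[(tert-butyldimethylsilyloxy)methyl]-4-iodo-6-methyl-1,2-bis(triethylsilyloxy)nona-4,8-diene | C=C(Br)C[C@H](C)/C=C(I)\C[C@](O[Si](CC)(CC)CC)(CO[Si](CC)(CC)CC)CO[Si](C)(C)C(C)(C)C | intermediate
19 | (2S,4E,6S)-8-bromo-2-[(tert-butyldimethylsilyloxy)methyl]-4-methoxy-6-methyl-1,2-bis(triethylsilyloxy)nona-4,8-diene | C=C(Br)C[C@H](C)/C=C(OC)\C[C@](O[Si](CC)(CC)CC)(CO[Si](CC)(CC)CC)CO[Si](C)(C)C(C)(C)C | intermediate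
20 | (2S,4E,6S)-8-bromo-2-[(tert-butyldimethylsilyloxy)methyl]-4-methoxy-6-methyl-2-(triethylsilyloxy)nona-4,8-dien-1-ol | C=C(Br)C[C@H](C)/C=C(OC)\C[C@](O[Si](CC)(CC)CC)(CO)CO[Si](C)(C)C(C)(C)C | intermediate
21 | (2R,4E,6S)-8-bromo-2-[(tert-butyldimethylsilyloxy)methyl]-4-methoxy-6-methyl-2-(triethylsilyloxy)nona-4,8-dienal | C=C(Br)C[C@H](C)/C=C(OC)\C[C@](O[Si](CC)(CC)CC)(C=O)CO[Si](C)(C)C(C)(C)C | intermediate
22 | dibutylboron (Z)-enolate of 1 | C/C=C(\OB(CCCC)CCCC)N1[C@H](Cc2ccccc2)COC1=O | intermediate (not isolated)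
23 | (R)-4-benzyl-3-[(2R,3R,4R,6E,8S)-10-bromo-4-[(tert-butyldimethylsilyloxy)methyl]-3-hydroxy-6-methoxy-2,8-dimethyl-4-(triethylsilyloxy)undeca-6,10-dienoyl]oxazolidin-2-one | O=C(N1[C@H](Cc2ccccc2)COC1=O)[C@H](C)[C@@H](O)[C@](O[Si](CC)(CC)CC)(CO[Si](C)(C)C(C)(C)C)C/C(OC)=C\[C@@H](C)CC(Br)=C | intermediate
24 | lithium percarboxylate of acid 25 | [Li+].[O-]OC(=O)[C@H](C)[C@@H](O)[C@](O[Si](CC)(CC)CC)(CO[Si](C)(C)C(C)(C)C)C/C(OC)=C\[C@@H](C)CC(Br)=C | intermediate (not isolated)
25 | (2R,3R,4R,6E,8S)-10-bromo-4-[(tert-butyldimethylsilyloxy)methyl]-3-hydroxy-6-methoxy-2,8-dimethyl-4-(triethylsilyloxy)undeca-6,10-dienoic acid | O=C(O)[C@H](C)[C@@H](O)[C@](O[Si](CC)(CC)CC)(CO[Si](C)(C)C(C)(C)C)C/C(OC)=C\[C@@H](C)CC(Br)=C | intermediate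
26 | pent-1-yn-3-ol (racemic) | CCC(O)C#C | starting material
27 | 3-ethyl-4-methyl-2,3-dihydro-1,2-oxamagnesole (chelated alkenylmagnesium alkoxide) | CCC1O[Mg]C=C1C | intermediate (not isolated)
28 | (Z)-1-iodo-2-methylpent-1-en-3-ol (racemic) | I/C=C(/C)C(O)CC | intermediate
29 | (Z)-1-iodo-2-methylpent-1-en-3-one | I/C=C(/C)C(=O)CC | intermediate
30 | (S,Z)-1-iodo-2-methylpent-1-en-3-ol | I/C=C(/C)[C@H](CC)O | intermediate
31 | (S,Z)-2-methyl-1-(trimethylstannyl)pent-1-en-3-ol | C[Sn](C)(C)/C=C(/C)[C@H](CC)O | intermediate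
32 | mixed anhydride of 25 with 2,4,6-trichlorobenzoic acid | O=C(OC(=O)c1c(Cl)cc(Cl)cc1Cl)[C@H](C)[C@@H](O)[C@](O[Si](CC)(CC)CC)(CO[Si](C)(C)C(C)(C)C)C/C(OC)=C\[C@@H](C)CC(Br)=C | intermediate (not isolated)
33 | (S,Z)-2-methyl-1-(trimethylstannyl)pent-1-en-3-yl (2R,3R,4R,6E,8S)-10-bromo-4-[(tert-butyldimethylsilyloxy)methyl]-3-hydroxy-6-methoxy-2,8-dimethyl-4-(triethylsilyloxy)undeca-6,10-dienoate | C[Sn](C)(C)/C=C(/C)[C@H](CC)OC(=O)[C@H](C)[C@@H](O)[C@](O[Si](CC)(CC)CC)(CO[Si](C)(C)C(C)(C)C)C/C(OC)=C\[C@@H](C)CC(Br)=C | intermediate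
34 | (S,Z)-2-methyl-1-(trimethylstannyl)pent-1-en-3-yl (2R,4R,6E,8S)-10-bromo-4-[(tert-butyldimethylsilyloxy)methyl]-6-methoxy-2,8-dimethyl-3-oxo-4-(triethylsilyloxy)undeca-6,10-dienoate | C[Sn](C)(C)/C=C(/C)[C@H](CC)OC(=O)[C@H](C)C(=O)[C@](O[Si](CC)(CC)CC)(CO[Si](C)(C)C(C)(C)C)C/C(OC)=C\[C@@H](C)CC(Br)=C | intermediate
35 | (3R,5R,7E,9S,12Z,14S)-5-[(tert-butyldimethylsilyloxy)methyl]-14-ethyl-7-methoxy-3,9,13-trimethyl-11-methylidene-5-(triethylsilyloxy)-1-oxacyclotetradeca-7,12-diene-2,4-dione | C=C1/C=C(/C)[C@H](CC)OC(=O)[C@H](C)C(=O)[C@](O[Si](CC)(CC)CC)(CO[Si](C)(C)C(C)(C)C)C/C(OC)=C\[C@@H](C)C1 | intermediate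
36 | (3R,5R,7E,9S,12Z,14S)-14-ethyl-5-hydroxy-5-(hydroxymethyl)-7-methoxy-3,9,13-trimethyl-11-methylidene-1-oxacyclotetradeca-7,12-diene-2,4-dione | C=C1/C=C(/C)[C@H](CC)OC(=O)[C@H](C)C(=O)[C@](O)(CO)C/C(OC)=C\[C@@H](C)C1 | target

**Step count and risks**

Total step count: 24.
Longest linear sequence: 17 steps (steps 1–4, 8–16, 21–24).

Steps most likely to fail:

Step 12 (copper-catalysed methoxylation). What may go wrong: loss of the primary triethylsilyl ether in hot carbonate–methanol followed by ring closure of the freed alkoxide onto C6, slow coupling at the hindered internal iodide, or competing reaction at the C10–Br bond. Fallback: from 18 the C–I bond alone is borylated (PdCl2(PPh3)2, PPh3, KOPh, bis(pinacolato)diboron, toluene, 50 °C; Miyaura borylation with retention) to the alkenyl pinacol boronate F1. This is coupled oxidatively with methanol at room temperature (Cu(OAc)2, Et3N, MeOH, air; Chan–Lam-type etherification of an alkenyl boronate) and comes back to the route at 19.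

Step 21 (esterification). What may go wrong: acylation at the C3 hydroxyl (β-lactone or oligomer formation) in place of the hindered allylic alcohol, addition of the free acid to the enol ether during handling, or protodestannylation of 31. Fallback: the ester bond is made first and the C2–C3 bond second. From 31, propionylation (propionyl chloride, pyridine, DMAP) gives the stannyl propionate F2. Its lithium enolate F3 (LiN(iPr)2, THF, −78 °C) adds to aldehyde 21 to give the β-hydroxy ester F4 as a mixture of C2/C3 diastereomers. Dess–Martin oxidation removes the C3 centre and gives 34 together with its C2 epimer F5, which equilibrates with 34 through the enol (trace Et3N) and is recycled after separation, so the fallback comes back to the route at 34. It gives up the auxiliary control of C2 in exchange for this equilibration.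

Step 23 (Stille macrocyclisation). What may go wrong: oligomerisation outrunning ring closure, or sluggish oxidative addition of the 2-bromoalkene so that protodestannylation or homocoupling of the stannane takes over. Fallback: the C10–C11 bond is made between fragments and the ring is closed at the ester instead. From acid 25 and stannyl alcohol 31, an intermolecular Stille coupling (Pd2(dba)3, AsPh3, CuI, DMF, no dilution needed) gives the dienyl hydroxy acid F6. Yamaguchi macrolactonisation at high dilution through the mixed anhydride F7 closes the C1–O bond to the 14-membered β-hydroxy lactone F8 (the hindered C3 hydroxyl should not compete). Dess–Martin oxidation at C3 then comes back to the route at 35.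

**Further compounds**

F1 | step 12 | (2S,4Z,6S)-8-bromo-2-[(tert-butyldimethylsilyloxy)methyl]-6-methyl-4-(4,4,5,5-tetramethyl-1,3,2-dioxaborolan-2-yl)-1,2-bis(triethylsilyloxy)nona-4,8-diene (boron in place of iodine, same geometry) | C=C(Br)C[C@H](C)/C=C(B1OC(C)(C)C(C)(C)O1)\C[C@](O[Si](CC)(CC)CC)(CO[Si](CC)(CC)CC)CO[Si](C)(C)C(C)(C)C
F2 | step 21 | (S,Z)-2-methyl-1-(trimethylstannyl)pent-1-en-3-yl propanoate | C[Sn](C)(C)/C=C(/C)[C@H](CC)OC(=O)CC
F3 | step 21 | lithium enolate of F2 (methyl cis to the alkoxy oxygen) | [Li+].C[Sn](C)(C)/C=C(/C)[C@H](CC)O/C([O-])=C\C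
F4 | step 21 | β-hydroxy ester as a mixture of C2/C3 diastereomers | C[Sn](C)(C)/C=C(/C)[C@H](CC)OC(=O)C(C)C(O)[C@](O[Si](CC)(CC)CC)(CO[Si](C)(C)C(C)(C)C)C/C(OC)=C\[C@@H](C)CC(Br)=C
F5 | step 21 | C2 epimer (2S) of 34 | C[Sn](C)(C)/C=C(/C)[C@H](CC)OC(=O)[C@@H](C)C(=O)[C@](O[Si](CC)(CC)CC)(CO[Si](C)(C)C(C)(C)C)C/C(OC)=C\[C@@H](C)CC(Br)=C
F6 | step 23 | dienyl hydroxy acid (C10–C11 joined; free C13 hydroxyl and C1 acid) | O=C(O)[C@H](C)[C@@H](O)[C@](O[Si](CC)(CC)CC)(CO[Si](C)(C)C(C)(C)C)C/C(OC)=C\[C@@H](C)CC(=C)/C=C(/C)[C@H](CC)O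
F7 | step 23 | mixed anhydride of F6 with 2,4,6-trichlorobenzoic acid | O=C(OC(=O)c1c(Cl)cc(Cl)cc1Cl)[C@H](C)[C@@H](O)[C@](O[Si](CC)(CC)CC)(CO[Si](C)(C)C(C)(C)C)C/C(OC)=C\[C@@H](C)CC(=C)/C=C(/C)[C@H](CC)O
F8 | step 23 | 14-membered β-hydroxy lactone (C3 carbinol of 35) | C=C1/C=C(/C)[C@H](CC)OC(=O)[C@H](C)[C@@H](O)[C@](O[Si](CC)(CC)CC)(CO[Si](C)(C)C(C)(C)C)C/C(OC)=C\[C@@H](C)C1
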